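## The problem

The target is a germacrane (ring C1–C10; C11–C13 on C7; C14 on C10; C15 on C4). Its ten-membered carbocycle carries an E C1=C10 alkene, a trans 4,5-epoxide with the free C15 hydroxymethyl group on C4, an isovalerate on O9, a (2R,3S)-3-hydroxy-2-methylbutanoate on O14, and on C7 a C11=C13 methylene branch whose C12 is an allylic acetate. A medium ring does not close by routine means, and both ring alkenes (C4=C5 is the precursor of the epoxide) must be trans within it. The ring stereocentres are 4S, 5R, 7S and 9S. C7 and C9 are 1,3-related across C8 and the epoxide is remote from both, so in a flexible cyclodecadiene none can be trusted to control another. Each must come from reagent control or by transfer from such a centre; C2′ and C3′ arrive with the acid. Four oxygens (O9, O12, O14, O15) must end as three different esters and one free alcohol, without a 1,3-acyl shift between O9 and O14. The fragile elements are the 2,3-epoxy alcohol facing C1=C10 across the ring (acid would cause transannular cyclisation), the cyclodeca-1(10),4-diene intermediates (Cope rearrangement on heating), the allylic acetate (ionised by zerovalent palladium) and the β-hydroxy ester. The enabling feature is that C6 is allylic to C4=C5 and can carry a sulfonyl carbanion, while C7 bears the C11 branch, whose methylene/oxymethyl pattern can be derived from a C11 tertiary alkoxide. C6–C7 is therefore the bond between an allyl anion and the C7 end of a 7,11-epoxide.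

## Retrosynthesis

**41 from 40.** The two C–O bonds of the oxirane are cut last. Any earlier placement would expose the epoxide to LiBHEt3, the aluminium amide or the acid used on the acetonide. Triene diol 40 has two fewer stereocentres and lacks the most fragile group. The forward step must pick C4=C5 among three alkenes and one of its faces; the free O15–H and a tartrate ligand do both.

**40 from 30 and 37.** The ester C–O bonds at O14 and O9 and the two silyl ethers are cut, leading through 39 and 38 to diol 30 and acid 37. The primary O14 is acylated before the secondary O9, so an acyl group never sits on O9 beside a free O14–H. Both hydroxyls come from one acetonide. The side-chain stereocentres are removed into 37, made from imide 31 and acetaldehyde 32 by an Evans syn-aldol (34, 35). The forward reaction must discriminate primary from secondary hydroxyl.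

**30 from 23.** The C11=C13 π bond and the C12–O bond are traced through acetate 29 and allylic alcohol 28 to the terminal 11,12-epoxide 27. This comes from diol 25, then PMB ether 24, then sulfone 23. Direct dehydration of the tertiary alcohol was set aside because three β-positions compete; the epoxide isomerisation can only choose between the C13 methyl and the hindered C7–H. The C6–S bond is cut here too.

**23 from 21.** C6–C7 is cut. It joins the only carbon that can be made nucleophilic next to a future ring alkene to a stereocentre, C7, whose configuration a Sharpless epoxide can supply by inversion. A cut at C2–C3 would give no stereochemical return; cuts at C7–C8 or C5–C10 are weighed below. Precursor 21 is acyclic, with both alkenes and C7, C9 and C11 already fixed. The forward step needs α-attack of the anion, attack at C7, and ring closure over oligomerisation.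

**21 from 11 and 17.** The C6–S bond goes back to allylic alcohol 19. The C1–C2 bond is cut between the two alkenes so that each geometry is made in its own small fragment: iodide 11 (C1, C7–C14) and dienol 17 (C2–C6, C15). The sp2–sp3 Suzuki coupling of borane 18 must keep the geometry of the vinyl iodide.

**11 from 2 and 3.** The epoxide C–O bonds go back to allylic alcohol 9 (epoxy alcohol 10 is its Sharpless product). The C12–O bond goes back to the prenyl terminus of 8. The acetal goes back to diol 7 and ester 6. The C9–C10 bond is cut to aldehyde 2 (from alcohol 1) and methyl propiolate 3. One iodo-aldol sets C9 and places iodine cis to the ester, which is the geometry needed for C2 cis to C14.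

**17 from 12.** The C3–C4 bond is cut to the vinyl stannane 15 (Stille vinylation gives 16). The C4–Sn bond comes from syn-hydrostannation of the symmetrical diol 12 (13, 14), which puts C3 trans to C6 with no regiochemical question.

## Roads not taken

**Alternative 1:** Both ring alkenes are removed at once. Bonds C1–C10 and C4–C5 are made by [2+2] photocycloaddition of enone A1 with cyclobutene A2, giving the cis-anti-cis tricyclic ketone A3. Heating then breaks C5–C10 and C1–C4 and releases the ten-membered dienone A4.
- Merits: the ring and both alkenes arise in two operations from small rings, without high dilution. C7 is fixed beforehand in A1, and the C9 carbonyl sits where oxygen is needed. In steps to the ring this road is better than the chosen one.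
- Weak points: head-to-tail orientation must hold while two quaternary centres (C10, C4) form from a 2-substituted enone, and the face is chosen only by the remote C7 substituent. The cycloreversion needs temperatures at which the cyclodeca-1,5-diene equilibrates by Cope rearrangement with a divinylcyclohexane and at which cis,trans isomers can form. C9 must afterwards be reduced to 9S in a flexible dienone with no controlling neighbour.
- Comparison: the chosen plan has a longer chain synthesis and a dilute ring closure. Against that it sets both geometries in acyclic fragments, never heats the diene and fixes C9 by a catalyst before closure.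

**Alternative 2:** C7–C8 is cut by a retro-Claisen step. Lactone A5 is methylenated to the twelve-membered allyl vinyl ether A6, whose [3,3] shift forms C7–C8, breaks O–C13 and contracts the ring to ketone A7.
- Merits: the C11=C13 methylene and the C12 oxygen appear directly, which is better than the four-step detour from tertiary alcohol 23 to acetate 29. The ring strain is introduced by a unimolecular shift from a lactone that is easier to close.
- Weak points: C7 is set only by the chair-or-boat choice of a macrocyclic transition state, with no nearby controlling element. A titanium methylenation must spare a conjugated lactone that also carries an epoxide. The shift needs heat while the product is a Cope-prone diene. C9 again arrives as a ketone.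
- Comparison: the chosen plan draws C7 from a Sharpless epoxide by inversion and keeps C9 as a preset alcohol, paying for this with the detour at C11–C13.

**Alternative 3:** The ring is excised from a decalin by reconnecting C5–C10. In the trans-decalin mesylate A8 the C5 alkoxide expels the antiperiplanar C1 mesylate to give the E-cyclodecenone A9.
- Merits: the alkene geometry is guaranteed by the stereospecific fragmentation, there is no dilution problem, and C7 and C9 are placed on a rigid bicycle. In certainty of the C1=C10 geometry it is at least as good as the chosen plan.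
- Weak points: A8 needs an angular oxymethyl group, a spiro-epoxide, a tertiary alcohol, a mesylate and two further substituents. The C7 branch and O9 cannot both be equatorial. The C5 alkoxide sits next to the spiro-epoxide and can open it before fragmenting. After the fragmentation a C5 ketone reduction and a Payne transposition must still deliver the 4,5-epoxide with both configurations right.
- Comparison: the chosen plan makes the epoxide in the last step under reagent control and accepts the entropic risk of a dilute macrocyclisation.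

Key step: step 15

Assumption: the (R)-oxazaborolidinium catalyst of step 2 is taken to direct the allenolate to the Re face of aldehyde 2; if the opposite sense is found, its enantiomer is used.
Assumption: 1, 3, 12, 31 and 32 are taken as commercial.

## Steps

Step 1
Reactants: 1 4-methylpent-3-en-1-ol
Product: 2 4-methylpent-3-enal
Conditions: Dess–Martin periodinane, CH2Cl2, 0 to 20 °C; used crude
Reagents that add atoms: none
Why: Dess–Martin oxidation of a primary alcohol under near-neutral conditions, which avoids conjugation of the β,γ-unsaturated aldehyde.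

Step 2
Reactants: 2 4-methylpent-3-enal; 3 methyl propiolate
Product: 6 methyl (2Z,3S)-3-hydroxy-2-(iodomethylidene)-6-methylhept-5-enoate, via silyl iodoallenolate 4 (not isolated), via O-trimethylsilyl adduct 5 (not isolated)
Conditions: Me3SiI, (R)-oxazaborolidinium salt [from (R)-α,α-diphenylprolinol and o-tolylboroxine, activated by HN(SO2CF3)2] (20 mol%), CH2Cl2, −78 °C; aq. HCl
Reagents that add atoms: iodotrimethylsilane, C[Si](C)(C)I
Why: Catalytic asymmetric iodo-aldol (three-component Mukaiyama-type coupling): iodide adds to 3 to give allenolate 4, which attacks the catalyst-bound aldehyde through its α-carbon; kinetic control at −78 °C leaves iodine cis to the ester (Z), and Re-face attack sets C9 as S.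

Step 3
Reactants: 6 iodo hydroxy ester
Product: 7 (2E,3S)-2-(iodomethylidene)-6-methylhept-5-ene-1,3-diol
Conditions: i-Bu2AlH (3.5 eq), CH2Cl2, −78 to −20 °C; aq. potassium sodium tartrate
Reagents that add atoms: none
Why: 1,2-Reduction of a β-iodoacrylate to the allylic alcohol by aluminium hydride; the vinyl iodide and the alkene geometry are untouched.

Step 4
Reactants: 7 iodo diol
Product: 8 (4S,5E)-5-(iodomethylidene)-2,2-dimethyl-4-(3-methylbut-2-en-1-yl)-1,3-dioxane
Conditions: Me2C(OMe)2, PPTS (cat.), CH2Cl2, 20 °C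
Reagents that add atoms: 2,2-dimethoxypropane, COC(C)(C)OC
Why: Acid-catalysed transacetalisation of a 1,3-diol; one acetal masks O9 and O14 together and is later removed by mild acid without touching silyl ethers.

Step 5
Reactants: 8 prenyl dioxane
Product: 9 (2E)-4-[(4S,5E)-5-(iodomethylidene)-2,2-dimethyl-1,3-dioxan-4-yl]-2-methylbut-2-en-1-ol
Conditions: SeO2 (0.3 eq), t-BuOOH, CH2Cl2, 0 to 20 °C
Reagents that add atoms: selenium dioxide, O=[Se]=O (transfers the oxygen); tert-butyl hydroperoxide, CC(C)(C)OO (terminal oxidant)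
Why: Selenium dioxide allylic oxidation (ene reaction then [2,3] shift) of a gem-dimethyl trisubstituted alkene, which oxidises the methyl trans to the chain and gives the E allylic alcohol; the iodoalkene is too electron-poor to react.

Step 6
Reactants: 9 allylic alcohol
Product: 10 [(2S,3S)-3-{[(4S,5E)-5-(iodomethylidene)-2,2-dimethyl-1,3-dioxan-4-yl]methyl}-2-methyloxiran-2-yl]methanol
Conditions: Ti(O-i-Pr)4 (10 mol%), L-(+)-diethyl tartrate (12 mol%), t-BuOOH, 4 Å sieves, CH2Cl2, −20 °C
Reagents that add atoms: tert-butyl hydroperoxide, CC(C)(C)OO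
Why: Katsuki–Sharpless epoxidation of an E-2-methylalk-2-en-1-ol; the L-(+)-tartrate complex gives the (2S,3S)-epoxy alcohol (7S,11S), independent of the remote C9 centre.

Step 7
Reactants: 10 epoxy alcohol
Product: 11 (4S,5E)-5-(iodomethylidene)-4-{[(2S,3S)-3-{[(4-methoxyphenyl)methoxy]methyl}-3-methyloxiran-2-yl]methyl}-2,2-dimethyl-1,3-dioxane
Conditions: NaH, 4-MeOC6H4CH2Cl, Bu4NI (cat.), THF/DMF, 0 to 20 °C
Reagents that add atoms: 4-methoxybenzyl chloride, COc1ccc(CCl)cc1
Why: Williamson etherification of the primary alkoxide, as in benzylations of trisubstituted 2,3-epoxy alcohols; the benzyl-type ether cannot migrate to the C11 alkoxide formed in step 15.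

Step 8
Reactants: 12 but-2-yne-1,4-diol
Product: 13 (2E)-2-(tributylstannyl)but-2-ene-1,4-diol
Conditions: Bu3SnH, PdCl2(PPh3)2 (2 mol%), THF, 0 to 20 °C
Reagents that add atoms: tributyltin hydride, CCCC[SnH](CCCC)CCCC
Why: Palladium-catalysed syn-hydrostannation of a symmetrical alkyne; tin and hydrogen add cis, so the later C3 substituent is trans to C6.

Step 9
Reactants: 13 stannyl diol
Product: 14 (2E)-4-[(tert-butyldimethylsilyl)oxy]-2-(tributylstannyl)but-2-en-1-ol
Conditions: t-BuMe2SiCl (1.0 eq), imidazole, CH2Cl2, −20 °C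
Reagents that add atoms: tert-butyldimethylsilyl chloride, CC(C)(C)[Si](C)(C)Cl
Why: Silylation goes to the less hindered hydroxyl (O6); the hydroxymethyl group geminal to the bulky tributylstannyl group (O15) is shielded.

Step 10
Reactants: 14 mono-silyl ether
Product: 15 tert-butyl{[(2E)-4-[(tert-butyldimethylsilyl)oxy]-2-(tributylstannyl)but-2-en-1-yl]oxy}diphenylsilane
Conditions: t-BuPh2SiCl, imidazole, DMF, 20 °C
Reagents that add atoms: tert-butyldiphenylsilyl chloride, CC(C)(C)[Si](Cl)(c1ccccc1)c1ccccc1
Why: Silylation under imidazole, where no silyl migration occurs; O15 receives the group that lasts to step 27.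

Step 11
Reactants: 15 bis-silyl stannane
Product: 16 tert-butyl{[(2Z)-3-{[(tert-butyldiphenylsilyl)oxy]methyl}penta-2,4-dien-1-yl]oxy}dimethylsilane
Conditions: CH2=CHBr, Pd(PPh3)4 (5 mol%), CuI (10 mol%), CsF, DMF, 45 °C
Reagents that add atoms: vinyl bromide, C=CBr
Why: Stille coupling with copper iodide and fluoride acceleration, as used for hindered 1-substituted vinyl stannanes; it proceeds with retention at the stannylated carbon.

Step 12
Reactants: 16 bis-silyl diene
Product: 17 (2Z)-3-{[(tert-butyldiphenylsilyl)oxy]methyl}penta-2,4-dien-1-ol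
Conditions: PPTS (0.2 eq), EtOH, 20 to 40 °C
Reagents that add atoms: none
Why: Acid-catalysed solvolysis removes the primary tert-butyldimethylsilyl ether much faster than the diphenyl analogue; it is done here, before the acid-labile acetal and epoxide are present.

Step 13
Reactants: 17 dienol; 11 vinyl iodide
Product: 19 (2Z)-3-{[(tert-butyldiphenylsilyl)oxy]methyl}-6-[(4S,5E)-4-{[(2S,3S)-3-{[(4-methoxyphenyl)methoxy]methyl}-3-methyloxiran-2-yl]methyl}-2,2-dimethyl-1,3-dioxan-5-ylidene]hex-2-en-1-ol, via alkylborane 18 (not isolated)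
Conditions: 17, 9-BBN-H (2.2 eq), THF, 0 to 20 °C; then 11, PdCl2(dppf) (5 mol%), AsPh3, Cs2CO3, DMF/H2O, 20 °C
Reagents that add atoms: none
Why: Anti-Markovnikov hydroboration of the monosubstituted vinyl group (the trisubstituted alkene is far slower), then B-alkyl Suzuki–Miyaura coupling with retention at the vinyl iodide, so C2 is cis to C14; the free hydroxyl is carried as its borinate, which is hydrolysed in the aqueous base.

Step 14
Reactants: 19 allylic alcohol
Product: 21 allylic phenyl sulfone (C6 sulfone of 19), via allylic mesylate 20 (not isolated)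
Conditions: MsCl, Et3N, THF, −40 °C; then PhSO2Na, Bu4NI (cat.), DMF, 20 °C
Reagents that add atoms: sodium benzenesulfinate, [Na+].[O-]S(=O)c1ccccc1
Why: Sulfonate formation then SN2 displacement by sulfinate through sulfur at a primary allylic carbon; the alkene geometry and the epoxide are unaffected.

Step 15
Reactants: 21 acyclic epoxy sulfone
Product: 23 cyclodecadienyl sulfone with C11 tertiary alcohol (7R,9S,11R; both C6 epimers), via lithiated sulfone 22 (not isolated)
Conditions: LiN(i-Pr)2 (1.2 eq), THF, −78 °C, 0.002 M; warm to 20 °C; aq. NH4Cl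
Reagents that add atoms: none
Why: Deprotonation at C6 gives the sulfonyl-stabilised allyl anion 22, which attacks C7 of the 7,11-epoxide from the side opposite the C7–O bond, forming C6–C7 and the ten-membered ring and leaving the C11 alkoxide. The closest known reaction type is the intramolecular opening of a trisubstituted terminal epoxide by a sulfur-stabilised allylic carbanion in farnesyl-type chains, which gives germacrane rings. The ring closes in the 10-exo-tet mode, the breaking C7–O bond lying outside the new ring. C7 is the stereocentre delivered: the SN2 opening inverts the 7S centre set in step 6 and gives the target configuration (7R by the sequence rule in 23 because C6 carries sulfur); C11 is untouched and C6 forms as both epimers, which is immaterial since sulfur is removed in step 16. Three selectivities are needed: α- over γ-attack of the anion (the sulfonyl group localises charge at C6, and γ-attack would need an eight-membered ring with a new quaternary centre), C7 over C11 (C11 is fully substituted and would demand the 11-endo mode), and closure over oligomerisation (high dilution, two preset trans trisubstituted alkenes, and a dioxane that holds C8 out of the C1=C10 plane). No other electrophile or acidic C–H competes, since the remaining oxygens are an acetal, a benzyl-type ether and a silyl ether.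

Step 16
Reactants: 23 cyclic sulfone
Product: 24 (1(10)E,4Z,7R,9S,11R)-15-[(tert-butyldiphenylsilyl)oxy]-9,14-(isopropylidenedioxy)-12-[(4-methoxyphenyl)methoxy]germacra-1(10),4-dien-11-ol
Conditions: PdCl2(dppp) (10 mol%), LiBHEt3 (4 eq), THF, 0 °C
Reagents that add atoms: none
Why: Palladium-catalysed hydride desulfonylation of an allylic sulfone: the C6–S bond ionises to a C4–C5–C6 allyl complex and hydride is delivered to the less substituted terminus C6, so the C4=C5 alkene keeps its position and, since C4 never becomes σ-bound, its geometry.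

Step 17
Reactants: 24 PMB ether
Product: 25 (1(10)E,4Z,7R,9S,11R)-15-[(tert-butyldiphenylsilyl)oxy]-9,14-(isopropylidenedioxy)germacra-1(10),4-diene-11,12-diol
Conditions: DDQ (1.3 eq), CH2Cl2/pH 7 buffer, 0 °C
Reagents that add atoms: none
Why: Oxidative cleavage of the 4-methoxybenzyl ether; water intercepts the oxocarbenium ion faster than the hindered tertiary hydroxyl, and the acetal and silyl ether are inert.

Step 18
Reactants: 25 diol
Product: 27 (7R,9S,11R)-11,12-epoxide of the protected germacra-1(10),4-diene, via primary tosylate 26 (not isolated)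
Conditions: TsCl, Et3N, DMAP (cat.), CH2Cl2, 0 °C; then K2CO3, MeOH, 20 °C
Reagents that add atoms: none
Why: Selective sulfonylation of the primary hydroxyl beside an unreactive tertiary one, then intramolecular Williamson closure (3-exo-tet) by the C11 alkoxide; C11 keeps its configuration.

Step 19
Reactants: 27 terminal epoxide
Product: 28 (1(10)E,4Z,7R,9S)-15-[(tert-butyldiphenylsilyl)oxy]-9,14-(isopropylidenedioxy)germacra-1(10),4,11(13)-trien-12-ol
Conditions: Et2AlCl and lithium 2,2,6,6-tetramethylpiperidide (4 eq each, premixed), toluene, 0 °C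
Reagents that add atoms: none
Why: Aluminium amide-mediated isomerisation of a 2-methyl-2-alkyl oxirane to the 2-substituted allylic alcohol: aluminium binds the oxygen and the amide removes a syn β-proton through a cyclic transition state, the C13 methyl being far more accessible than the hindered C7–H.

Step 20
Reactants: 28 allylic alcohol
Product: 29 (1(10)E,4Z,7R,9S)-15-[(tert-butyldiphenylsilyl)oxy]-9,14-(isopropylidenedioxy)germacra-1(10),4,11(13)-trien-12-yl acetate
Conditions: Ac2O, pyridine, DMAP (cat.), CH2Cl2, 0 °C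
Reagents that add atoms: acetic anhydride, CC(=O)OC(C)=O
Why: DMAP-catalysed acetylation of the only free hydroxyl; it comes after the palladium step so that the allylic acetate never meets zerovalent palladium.

Step 21
Reactants: 29 acetonide acetate
Product: 30 (1(10)E,4Z,7R,9S)-12-acetoxy-15-[(tert-butyldiphenylsilyl)oxy]germacra-1(10),4,11(13)-triene-9,14-diol
Conditions: PPTS (cat.), MeOH, 20 °C
Reagents that add atoms: none
Why: Acid-catalysed transketalisation to methanol; the catalyst is too weak to protonate the ring alkenes (both deactivated by allylic oxygen) or to cleave the silyl ether, and the temperature stays below that of the Cope rearrangement.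

Step 22
Reactants: 31 (4R)-4-benzyl-3-propanoyl-1,3-oxazolidin-2-one; 32 acetaldehyde
Product: 34 (4R)-4-benzyl-3-[(2R,3S)-3-hydroxy-2-methylbutanoyl]-1,3-oxazolidin-2-one, via Z boron enolate 33 (not isolated)
Conditions: Bu2BOTf, i-Pr2NEt, CH2Cl2, −78 to 0 °C; CH3CHO, −78 to 0 °C; pH 7 buffer, MeOH, H2O2
Reagents that add atoms: none
Why: Evans syn-aldol: the Z boron enolate reacts through a closed chair transition state with the auxiliary dipole opposed, which from the (R)-benzyl auxiliary gives the (2R,3S) syn adduct.

Step 23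
Reactants: 34 aldol adduct
Product: 35 (4R)-4-benzyl-3-[(2R,3S)-2-methyl-3-(triethylsilyloxy)butanoyl]-1,3-oxazolidin-2-one
Conditions: Et3SiCl, imidazole, DMF, 0 °C
Reagents that add atoms: chlorotriethylsilane, CC[Si](Cl)(CC)CC
Why: Silylation of the secondary hydroxyl prevents self-acylation in step 25; the triethylsilyl group leaves with the O15 silyl group in step 27.

Step 24
Reactants: 35 silylated imide
Product: 37 (2R,3S)-2-methyl-3-(triethylsilyloxy)butanoic acid, via peroxy acid 36 (not isolated)
Conditions: LiOH, H2O2, THF/H2O, 0 °C; then Na2SO3; aq. NaHSO4 to pH 4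
Reagents that add atoms: hydrogen peroxide, OO
Why: Hydroperoxide cleavage of the N-acyl oxazolidinone at the exocyclic carbonyl, then sulfite reduction of the peracid; the α-centre is not epimerised under these conditions.

Step 25
Reactants: 30 ring diol; 37 silyloxy acid
Product: 38 14-O-[(2R,3S)-2-methyl-3-(triethylsilyloxy)butanoyl] derivative of 30 (O9–H free)
Conditions: 37 (1.05 eq), EDC·HCl, DMAP (0.1 eq), CH2Cl2, −20 to 0 °C
Reagents that add atoms: none
Why: Steglich esterification; the primary allylic O14–H reacts well ahead of the secondary O9–H, which is flanked by the ring and the alkene, and a primary ester has no drive to migrate to O9.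

Step 26
Reactants: 38 mono-ester
Product: 39 9-O-(3-methylbutanoyl) derivative of 38
Conditions: (i-PrCH2CO)2O, DMAP, pyridine, CH2Cl2, 20 °C
Reagents that add atoms: 3-methylbutanoic anhydride, CC(C)CC(=O)OC(=O)CC(C)C
Why: DMAP-catalysed acylation of the remaining secondary allylic alcohol with an unhindered anhydride.

Step 27
Reactants: 39 bis-silyl triester
Product: 40 (1(10)E,4Z,7R,9S)-12-acetoxy-15-hydroxy-9-(3-methylbutanoyloxy)germacra-1(10),4,11(13)-trien-14-yl (2R,3S)-3-hydroxy-2-methylbutanoate
Conditions: HF·pyridine, pyridine, THF, 0 to 20 °C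
Reagents that add atoms: none
Why: Buffered fluoride cleavage of both silyl ethers; the three esters are stable to it and no base is present that could cause acyl shift or retro-aldol cleavage.

Step 28
Reactants: 40 triene diol
Product: 41 (4S,5R,7S,9S)-12-acetoxy-4,5-epoxy-15-hydroxy-9-(3-methylbutanoyloxy)germacra-1(10)E,11(13)-dien-14-yl (2R,3S)-3-hydroxy-2-methylbutanoate (the target)
Conditions: Ti(O-i-Pr)4 (1.1 eq), L-(+)-diethyl tartrate (1.3 eq), t-BuOOH, 4 Å sieves, CH2Cl2, −25 °C; non-acidic work-up
Reagents that add atoms: tert-butyl hydroperoxide, CC(C)(C)OO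
Why: Katsuki–Sharpless epoxidation: only C4=C5 bears an allylic hydroxyl, so the other two alkenes are ignored, and the L-(+)-tartrate complex delivers oxygen to the face that gives 4S,5R, the same sense as in step 6; the trans alkene gives the trans epoxide.

## Compound list

1 | 4-methylpent-3-en-1-ol | CC(C)=CCCO | starting material
2 | 4-methylpent-3-enal | CC(C)=CCC=O | intermediate
3 | methyl propiolate | C#CC(=O)OC | starting material
4 | 1-iodo-3-methoxy-3-(trimethylsilyloxy)propa-1,2-diene (not isolated) | COC(O[Si](C)(C)C)=C=CI | intermediate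
5 | methyl (2Z,3S)-2-(iodomethylidene)-6-methyl-3-(trimethylsilyloxy)hept-5-enoate (not isolated) | CC(C)=CC[C@H](O[Si](C)(C)C)/C(C(=O)OC)=C/I | intermediate
6 | methyl (2Z,3S)-3-hydroxy-2-(iodomethylidene)-6-methylhept-5-enoate | CC(C)=CC[C@H](O)/C(C(=O)OC)=C/I | intermediate
7 | (2E,3S)-2-(iodomethylidene)-6-methylhept-5-ene-1,3-diol | CC(C)=CC[C@H](O)/C(CO)=C/I | intermediate
8 | (4S,5E)-5-(iodomethylidene)-2,2-dimethyl-4-(3-methylbut-2-en-1-yl)-1,3-dioxane | I/C=C1\COC(C)(C)O[C@H]1CC=C(C)C | intermediate
9 | (2E)-4-[(4S,5E)-5-(iodomethylidene)-2,2-dimethyl-1,3-dioxan-4-yl]-2-methylbut-2-en-1-ol | I/C=C1\COC(C)(C)O[C@H]1C/C=C(C)/CO | intermediate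
10 | [(2S,3S)-3-{[(4S,5E)-5-(iodomethylidene)-2,2-dimethyl-1,3-dioxan-4-yl]methyl}-2-methyloxiran-2-yl]methanol | I/C=C1\COC(C)(C)O[C@H]1C[C@@H]2O[C@@]2(C)CO | intermediate
11 | (4S,5E)-5-(iodomethylidene)-4-{[(2S,3S)-3-{[(4-methoxyphenyl)methoxy]methyl}-3-methyloxiran-2-yl]methyl}-2,2-dimethyl-1,3-dioxane | I/C=C1\COC(C)(C)O[C@H]1C[C@@H]2O[C@@]2(C)COCc3ccc(OC)cc3 | intermediate
12 | but-2-yne-1,4-diol | OCC#CCO | starting material
13 | (2E)-2-(tributylstannyl)but-2-ene-1,4-diol | OC/C=C(\CO)[Sn](CCCC)(CCCC)CCCC | intermediate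
14 | (2E)-4-[(tert-butyldimethylsilyl)oxy]-2-(tributylstannyl)but-2-en-1-ol | CC(C)(C)[Si](C)(C)OC/C=C(\CO)[Sn](CCCC)(CCCC)CCCC | intermediate
15 | tert-butyl{[(2E)-4-[(tert-butyldimethylsilyl)oxy]-2-(tributylstannyl)but-2-en-1-yl]oxy}diphenylsilane | CC(C)(C)[Si](C)(C)OC/C=C(\CO[Si](c1ccccc1)(c1ccccc1)C(C)(C)C)[Sn](CCCC)(CCCC)CCCC | intermediate
16 | tert-butyl{[(2Z)-3-{[(tert-butyldiphenylsilyl)oxy]methyl}penta-2,4-dien-1-yl]oxy}dimethylsilane | CC(C)(C)[Si](C)(C)OC/C=C(\CO[Si](c1ccccc1)(c1ccccc1)C(C)(C)C)C=C | intermediate
17 | (2Z)-3-{[(tert-butyldiphenylsilyl)oxy]methyl}penta-2,4-dien-1-ol | OC/C=C(\CO[Si](c1ccccc1)(c1ccccc1)C(C)(C)C)C=C | intermediate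
18 | 9-[(3Z)-3-{[(tert-butyldiphenylsilyl)oxy]methyl}-5-(9-borabicyclo[3.3.1]nonan-9-yloxy)pent-3-en-1-yl]-9-borabicyclo[3.3.1]nonane (not isolated) | C(C/C(CO[Si](c1ccccc1)(c1ccccc1)C(C)(C)C)=C/COB1C2CCCC1CCC2)B1C2CCCC1CCC2 | intermediate
19 | (2Z)-3-{[(tert-butyldiphenylsilyl)oxy]methyl}-6-[(4S,5E)-4-{[(2S,3S)-3-{[(4-methoxyphenyl)methoxy]methyl}-3-methyloxiran-2-yl]methyl}-2,2-dimethyl-1,3-dioxan-5-ylidene]hex-2-en-1-ol | OC/C=C(CO[Si](c1ccccc1)(c1ccccc1)C(C)(C)C)/CC/C=C1\COC(C)(C)O[C@H]1C[C@@H]2O[C@@]2(C)COCc3ccc(OC)cc3 | intermediate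
20 | methanesulfonate of 19 at O6 (not isolated) | CS(=O)(=O)OC/C=C(CO[Si](c1ccccc1)(c1ccccc1)C(C)(C)C)/CC/C=C1\COC(C)(C)O[C@H]1C[C@@H]2O[C@@]2(C)COCc3ccc(OC)cc3 | intermediate
21 | acyclic epoxy sulfone: C6 phenylsulfonyl; 4Z (C3 trans to C6); 1(10)E; 9,14-acetonide (9S); (7S,11S)-7,11-epoxide; O12 4-methoxybenzyl; O15 tert-butyldiphenylsilyl | O=S(=O)(c1ccccc1)C/C=C(CO[Si](c1ccccc1)(c1ccccc1)C(C)(C)C)/CC/C=C1\COC(C)(C)O[C@H]1C[C@@H]2O[C@@]2(C)COCc3ccc(OC)cc3 | intermediate
22 | C6-lithio derivative of 21 (not isolated) | [Li]C(/C=C(CO[Si](c1ccccc1)(c1ccccc1)C(C)(C)C)/CC/C=C1\COC(C)(C)O[C@H]1C[C@@H]2O[C@@]2(C)COCc3ccc(OC)cc3)S(=O)(=O)c1ccccc1 | intermediate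
23 | (1(10)E,4Z,7R,9S,11R)-15-[(tert-butyldiphenylsilyl)oxy]-9,14-(isopropylidenedioxy)-12-[(4-methoxyphenyl)methoxy]-6-(phenylsulfonyl)germacra-1(10),4-dien-11-ol, both C6 epimers | C[C@](O)(COCc1ccc(OC)cc1)[C@H]1C[C@@H]2OC(C)(C)OC/C2=C\CC/C(CO[Si](c3ccccc3)(c3ccccc3)C(C)(C)C)=C/C1S(=O)(=O)c1ccccc1 | intermediate
24 | (1(10)E,4Z,7R,9S,11R)-15-[(tert-butyldiphenylsilyl)oxy]-9,14-(isopropylidenedioxy)-12-[(4-methoxyphenyl)methoxy]germacra-1(10),4-dien-11-ol | C[C@](O)(COCc1ccc(OC)cc1)[C@H]1C[C@@H]2OC(C)(C)OC/C2=C\CC/C(CO[Si](c3ccccc3)(c3ccccc3)C(C)(C)C)=C/C1 | intermediate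
25 | (1(10)E,4Z,7R,9S,11R)-15-[(tert-butyldiphenylsilyl)oxy]-9,14-(isopropylidenedioxy)germacra-1(10),4-diene-11,12-diol | C[C@](O)(CO)[C@H]1C[C@@H]2OC(C)(C)OC/C2=C\CC/C(CO[Si](c3ccccc3)(c3ccccc3)C(C)(C)C)=C/C1 | intermediate
26 | 12-O-(4-methylbenzenesulfonyl) derivative of 25 (not isolated) | Cc1ccc(cc1)S(=O)(=O)OC[C@](C)(O)[C@H]1C[C@@H]2OC(C)(C)OC/C2=C\CC/C(CO[Si](c3ccccc3)(c3ccccc3)C(C)(C)C)=C/C1 | intermediate
27 | (1(10)E,4Z,7R,9S,11R)-15-[(tert-butyldiphenylsilyl)oxy]-11,12-epoxy-9,14-(isopropylidenedioxy)germacra-1(10),4-diene | C[C@]1(CO1)[C@H]2C[C@@H]3OC(C)(C)OC/C3=C\CC/C(CO[Si](c4ccccc4)(c4ccccc4)C(C)(C)C)=C/C2 | intermediate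
28 | (1(10)E,4Z,7R,9S)-15-[(tert-butyldiphenylsilyl)oxy]-9,14-(isopropylidenedioxy)germacra-1(10),4,11(13)-trien-12-ol | C=C(CO)[C@H]1C[C@@H]2OC(C)(C)OC/C2=C\CC/C(CO[Si](c3ccccc3)(c3ccccc3)C(C)(C)C)=C/C1 | intermediate
29 | (1(10)E,4Z,7R,9S)-15-[(tert-butyldiphenylsilyl)oxy]-9,14-(isopropylidenedioxy)germacra-1(10),4,11(13)-trien-12-yl acetate | C=C(COC(C)=O)[C@H]1C[C@@H]2OC(C)(C)OC/C2=C\CC/C(CO[Si](c3ccccc3)(c3ccccc3)C(C)(C)C)=C/C1 | intermediate
30 | (1(10)E,4Z,7R,9S)-12-acetoxy-15-[(tert-butyldiphenylsilyl)oxy]germacra-1(10),4,11(13)-triene-9,14-diol | C=C(COC(C)=O)[C@H]1C[C@H](O)/C(CO)=C/CC/C(CO[Si](c2ccccc2)(c2ccccc2)C(C)(C)C)=C/C1 | intermediate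
31 | (4R)-4-benzyl-3-propanoyl-1,3-oxazolidin-2-one | CCC(=O)N1[C@H](Cc2ccccc2)COC1=O | starting material
32 | acetaldehyde | CC=O | starting material
33 | Z dibutylboron enolate of 31 (not isolated) | C/C=C(\OB(CCCC)CCCC)N1[C@H](Cc2ccccc2)COC1=O | intermediate
34 | (4R)-4-benzyl-3-[(2R,3S)-3-hydroxy-2-methylbutanoyl]-1,3-oxazolidin-2-one | C[C@H](O)[C@@H](C)C(=O)N1[C@H](Cc2ccccc2)COC1=O | intermediate
35 | (4R)-4-benzyl-3-[(2R,3S)-2-methyl-3-(triethylsilyloxy)butanoyl]-1,3-oxazolidin-2-one | C[C@H](O[Si](CC)(CC)CC)[C@@H](C)C(=O)N1[C@H](Cc2ccccc2)COC1=O | intermediate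
36 | (2R,3S)-2-methyl-3-(triethylsilyloxy)butaneperoxoic acid (not isolated) | C[C@H](O[Si](CC)(CC)CC)[C@@H](C)C(=O)OO | intermediate
37 | (2R,3S)-2-methyl-3-(triethylsilyloxy)butanoic acid | C[C@H](O[Si](CC)(CC)CC)[C@@H](C)C(=O)O | intermediate
38 | (1(10)E,4Z,7R,9S)-12-acetoxy-15-[(tert-butyldiphenylsilyl)oxy]-9-hydroxygermacra-1(10),4,11(13)-trien-14-yl (2R,3S)-2-methyl-3-(triethylsilyloxy)butanoate | C=C(COC(C)=O)[C@H]1C[C@H](O)/C(COC(=O)[C@H](C)[C@H](C)O[Si](CC)(CC)CC)=C/CC/C(CO[Si](c2ccccc2)(c2ccccc2)C(C)(C)C)=C/C1 | intermediate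
39 | (1(10)E,4Z,7R,9S)-12-acetoxy-15-[(tert-butyldiphenylsilyl)oxy]-9-(3-methylbutanoyloxy)germacra-1(10),4,11(13)-trien-14-yl (2R,3S)-2-methyl-3-(triethylsilyloxy)butanoate | C=C(COC(C)=O)[C@H]1C[C@H](OC(=O)CC(C)C)/C(COC(=O)[C@H](C)[C@H](C)O[Si](CC)(CC)CC)=C/CC/C(CO[Si](c2ccccc2)(c2ccccc2)C(C)(C)C)=C/C1 | intermediate
40 | (1(10)E,4Z,7R,9S)-12-acetoxy-15-hydroxy-9-(3-methylbutanoyloxy)germacra-1(10),4,11(13)-trien-14-yl (2R,3S)-3-hydroxy-2-methylbutanoate | C=C(COC(C)=O)[C@H]1C[C@H](OC(=O)CC(C)C)/C(COC(=O)[C@H](C)[C@H](C)O)=C/CC/C(CO)=C/C1 | intermediate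
41 | (4S,5R,7S,9S)-12-acetoxy-4,5-epoxy-15-hydroxy-9-(3-methylbutanoyloxy)germacra-1(10)E,11(13)-dien-14-yl (2R,3S)-3-hydroxy-2-methylbutanoate | C=C(COC(C)=O)[C@H]1C[C@H](OC(=O)CC(C)C)/C(COC(=O)[C@H](C)[C@H](C)O)=C/CC[C@@]2(CO)O[C@@H]2C1 | target

## Step count and least certain steps

Total: 28 steps. Longest linear sequence: 20 steps (1–7, 13–21, 25–28); the dienol branch (8–12) and the acid branch (22–24) are shorter.

**Step 15 (key step).** Ring closure may lose to intermolecular epoxide opening, or to proton abstraction at C8 or C13 by the carbanion (elimination to an allylic alcohol), because a ten-membered transition state is strained and the lithiated sulfone is only a moderate nucleophile toward a trisubstituted epoxide. Fallback, keeping the C6–C7 disconnection: from 19, mesylate 20 is displaced with PhSNa to give the allylic phenyl sulfide F1. Its more nucleophilic sulfur-stabilised anion (n-BuLi with 1,4-diazabicyclo[2.2.2]octane, THF, −78 °C) closes the ring to the cyclic sulfide F2. Oxidation at sulfur with (NH4)6Mo7O24/H2O2 then gives 23, where the route is rejoined.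

**Step 2.** The enantioselectivity or the Z selectivity may be insufficient, or the β,γ-unsaturated aldehyde may isomerise under the Lewis acid. Fallback: from 2 and 3 the racemic adduct F3 is made with MgI2 in CH2Cl2. A lipase from Burkholderia cepacia with vinyl acetate then acetylates the R enantiomer (the usual empirical preference) to acetate F4 and leaves 6, where the route is rejoined.

**Step 5.** Conversion may stall, or over-oxidation to the enal may take over, as is common for selenium dioxide on a functionalised substrate. Fallback: from 8 the prenyl alkene is cleaved (OsO4 cat., NaIO4, 2,6-lutidine) to aldehyde F5. Wittig reaction with Ph3P=C(CH3)CO2Et gives the E enoate F6, and i-Bu2AlH gives 9.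

**Step 16.** Hydride delivery at C4 instead of C6 would move the alkene to C5=C6, and syn/anti exchange of the allyl complex would erode the ring-alkene geometry. Fallback: 23 is reduced directly to 24 by electron transfer (sodium amalgam, Na2HPO4, MeOH, −20 °C), a different mechanism that involves no allyl-metal complex and no new compound.

**Step 19.** Proton abstraction at C7 would give the tetrasubstituted C7=C11 isomer, and Lewis-acid opening at C11 with hydride shift would give an aldehyde. Fallback: from 25 the primary hydroxyl is acetylated (Ac2O, pyridine, 0 °C) to hydroxy acetate F7, whose tertiary alcohol is dehydrated by syn-elimination with the Burgess reagent to give 29 directly, bypassing 27 and 28.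

**Step 28.** Poor facial selectivity is possible if the ring conformer that exposes the required face of C4=C5 is disfavoured, and the titanium alkoxide may open the product across the ring. Fallback: 39 is epoxidised at its only electron-rich alkene with a fructose-derived chiral dioxirane (KHSO5, buffered), the ketone antipode being chosen for 4S,5R, to give silyl-protected epoxide F8. Buffered HF·pyridine then gives 41.

## Further compounds

F1 | step 15 | allylic phenyl sulfide corresponding to 21 (SPh at C6) | c1ccccc1SC/C=C(CO[Si](c1ccccc1)(c1ccccc1)C(C)(C)C)/CC/C=C1\COC(C)(C)O[C@H]1C[C@@H]2O[C@@]2(C)COCc3ccc(OC)cc3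
F2 | step 15 | cyclic sulfide corresponding to 23 (SPh at C6, both epimers) | C[C@](O)(COCc1ccc(OC)cc1)[C@H]1C[C@@H]2OC(C)(C)OC/C2=C\CC/C(CO[Si](c3ccccc3)(c3ccccc3)C(C)(C)C)=C/C1Sc1ccccc1
F3 | step 2 | methyl (2Z)-3-hydroxy-2-(iodomethylidene)-6-methylhept-5-enoate, racemate | CC(C)=CCC(O)/C(C(=O)OC)=C/I
F4 | step 2 | methyl (2Z,3R)-3-acetoxy-2-(iodomethylidene)-6-methylhept-5-enoate | CC(C)=CC[C@@H](OC(C)=O)/C(C(=O)OC)=C/I
F5 | step 5 | [(4S,5E)-5-(iodomethylidene)-2,2-dimethyl-1,3-dioxan-4-yl]acetaldehyde | I/C=C1\COC(C)(C)O[C@H]1CC=O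
F6 | step 5 | ethyl (2E)-4-[(4S,5E)-5-(iodomethylidene)-2,2-dimethyl-1,3-dioxan-4-yl]-2-methylbut-2-enoate | I/C=C1\COC(C)(C)O[C@H]1C/C=C(C)/C(=O)OCC
F0 | step 16 | none | none
F7 | step 19 | 12-O-acetyl derivative of diol 25 | C[C@](O)(COC(C)=O)[C@H]1C[C@@H]2OC(C)(C)OC/C2=C\CC/C(CO[Si](c3ccccc3)(c3ccccc3)C(C)(C)C)=C/C1
F8 | step 28 | (4S,5R)-4,5-epoxide of 39 | C=C(COC(C)=O)[C@H]1C[C@H](OC(=O)CC(C)C)/C(COC(=O)[C@H](C)[C@H](C)O[Si](CC)(CC)CC)=C/CC[C@@]2(CO[Si](c3ccccc3)(c3ccccc3)C(C)(C)C)O[C@@H]2C1
A1 | alternative 1 | (5R)-5-[3-(acetyloxy)prop-1-en-2-yl]-2-{[(tert-butyldimethylsilyl)oxy]methyl}cyclohex-2-en-1-one | C=C(COC(C)=O)[C@H]1CC(=O)C(CO[Si](C)(C)C(C)(C)C)=CC1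
A2 | alternative 1 | tert-butyl(cyclobut-1-en-1-ylmethoxy)diphenylsilane | CC(C)(C)[Si](OCC1=CCC1)(c1ccccc1)c1ccccc1
A3 | alternative 1 | cis-anti-cis tricyclic photoadduct (cyclohexanone fused to a bicyclo[2.2.0]hexane) | C=C(COC(C)=O)[C@H]1CC(=O)[C@@]2(CO[Si](C)(C)C(C)(C)C)[C@@H](C1)[C@]3(CO[Si](c4ccccc4)(c4ccccc4)C(C)(C)C)CC[C@@H]32
A4 | alternative 1 | ten-membered 1(10),4-dien-9-one from cycloreversion | C=C(COC(C)=O)[C@H]1CC(=O)/C(CO[Si](C)(C)C(C)(C)C)=C/CC/C(CO[Si](c2ccccc2)(c2ccccc2)C(C)(C)C)=C/C1
A5 | alternative 2 | twelve-membered epoxy lactone (O joins C9 and C13) | O=C1/C(COCc2ccc(OC)cc2)=C/CC[C@@]2(CO[Si](c3ccccc3)(c3ccccc3)C(C)(C)C)O[C@@H]2C/C=C(CO[Si](CC)(CC)CC)/CO1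
A6 | alternative 2 | twelve-membered allyl vinyl ether (C8H2=C9–O–C13) | C=C1/C(COCc2ccc(OC)cc2)=C/CC[C@@]2(CO[Si](c3ccccc3)(c3ccccc3)C(C)(C)C)O[C@@H]2C/C=C(CO[Si](CC)(CC)CC)/CO1
A7 | alternative 2 | epoxy cyclodecenone with the complete C7 side chain | C=C(CO[Si](CC)(CC)CC)[C@H]1CC(=O)/C(COCc2ccc(OC)cc2)=C/CC[C@@]2(CO[Si](c3ccccc3)(c3ccccc3)C(C)(C)C)O[C@@H]2C1
A8 | alternative 3 | trans-decalin C5 alcohol with equatorial C1 mesylate and 4,15-spiro-epoxide | C=C(CO[Si](CC)(CC)CC)[C@H]1C[C@H](O[Si](C)(C)C(C)(C)C)[C@]3(COCc2ccc(OC)cc2)[C@@H](OS(C)(=O)=O)CC[C@@]2(CO2)[C@@]3(O)C1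
A9 | alternative 3 | E-cyclodecenone with 4,15-epoxide | C=C(CO[Si](CC)(CC)CC)[C@H]1C[C@H](O[Si](C)(C)C(C)(C)C)/C(COCc2ccc(OC)cc2)=C/CC[C@@]2(CO2)C(=O)C1
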